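Start from the south-east flask and turn the question round: what would have to be true for half of its starting material to become target? That takes 185 mM of target, and with one reagent per target the 80.0 mM charged is less. Reagent is the limiting reagent there, and the ceiling is 21.6% of the starting material.

| setting | east | west | south | north-east | south-east |
|---|---|---|---|---|---|
| starting material | 80.0 mM | 40.0 mM | 160 mM | 80.0 mM | 370 mM |
| reagent | 80.0 mM | 40.0 mM | 80.0 mM | 240 mM | 80.0 mM |
| catalyst | 0.160 mM | 0.160 mM | 0.160 mM | 0.160 mM | 0.160 mM |
| time |  |  |  |  | 14 min |

| east run: time / min | east run: [target] / mM | west run: time / min | west run: [target] / mM | south run: time / min | south run: [target] / mM | north-east run: time / min | north-east run: [target] / mM |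
|---|---|---|---|---|---|---|---|
| 2.0 | 12.8 | 2.0 | 7.4 | 2.0 | 18.8 | 2.0 | 10.4 |
| 4.0 | 19.9 | 4.0 | 14.2 | 4.0 | 31.7 | 4.0 | 11.3 |
| 6.0 | 27.3 | 6.0 | 17.4 | 6.0 | 41.3 | 6.0 | 12.6 |
| 8.0 | 31.2 | 8.0 | 20.3 | 8.0 | 46.7 | 8.0 | 11.9 |
| 10 | 34.7 | 10 | 22.0 | 10 | 49.5 | 10 | 11.2 |
| 12 | 36.7 | 12 | 22.9 | 12 | 48.8 | 12 | 9.6 |
| 14 | 38.4 | 14 | 24.6 | 14 | 50.6 | 14 | 9.3 |

(scatter of a reading: 0.6 mM)

1. the power of [reagent] that the first rate follows, about the charge of the east run; measure it at two percent of starting material made into target
2. the power of [starting material] that the first rate follows, about the charge of the east run; measure it at two percent of starting material made into target (one fixed amount of target, the same in the runs compared)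
3. target in the south-east run at 14 min, as a share of the starting material charged

- Overall: starting material + reagent -> target, with catalyst as catalyst.
- Constant volume, constant temperature.
- What is held in complexes is read along with the free species.
- An order is taken over about fifteen percent of the charge, up and down.

Even that ceiling asks that reagent turn into target and that the target stay. The north-east run, with 240 mM of reagent, reads 12.6 mM at 6.0 min and falls to 9.3 mM by 14 min, so I take it that reagent eats target. Suppose target is made at a steady rate r and drained at κ[target]. Integrating that over the time r needs to use the reagent charge gives the target as a share of that charge: (1 − e^−a)/a, with a = κ × that time.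

The south run at 14 min reads 50.6 mM, which is 63.2% of its reagent, and the formula meets this at a = 0.999. That is the south run's race number, the drain constant times the time its reagent charge lasts at the making rate. The ceiling needs a race number near zero.

South-east has the reagent charge of the south run, so I hold κ the same and let a fall as making speeds up. At 2.0 min, doubling the starting material from east to south raises the reading 1.47-fold, a power of 0.555. Carried to 370 mM, my power speeds making 1.59-fold, so a = 0.628. The formula then keeps 74.3% of the reagent as target, 59.4 mM, or 16.1% of the starting material.

The forecast gives 0.3 for reagent, 0.72 for starting material, higher than my power, and 16% for a plateau “limited by reagent and catalyst life”.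

The flask gives 15.3%, with powers 0.092 in reagent and 0.62 in starting material.

    catalyst + starting material ⇌ catalyst-substrate complex (1944 M⁻¹ min⁻¹, 72.60 min⁻¹)
    catalyst-substrate complex + reagent → target + catalyst (11340 M⁻¹ min⁻¹)
    target + reagent → side product (2.772 M⁻¹ min⁻¹)
    2 starting material ⇌ idle substrate dimer, settled at all times (26.30 M⁻¹)

The south run makes target at 1.5 times the rate of the east run, both where the same amount has been made. The south-east result is 70.8% of its reagent charge, against my 74.3%. The east run has the same reagent charge, so its race number is 1.50, and the formula gives 41.4 mM against a reading of 38.4 mM at 14 min.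

The earlier runs and the new flask are simulated for substances that don't exist; noise was put on by code.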